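The earlier runs and the new flask were computed for an exercise; the scatter is artificial.

- Adding two columns comes first: in elm at 8.00 h, monomer in chains and free monomer together make 27.0% of the charge, so a side loss took the rest.

| setting | elm | birch | noon | autumn |
|---|---|---|---|---|
| free monomer | 0.10 M | 0.10 M | 0.10 M | 0.10 M |
| initiator | 0.67 mM | 1.4 mM | 1.0 mM | 0.50 mM |
| remark | run made earlier | run made earlier |  |  |
| time |  |  | 12 h | 12 h |

- elm (time / h: monomer in chains / %, free monomer / %): 0.667: 2.5, 63.1; 1.00: 3.6, 52.7; 2.00: 6.9, 33.4; 3.00: 11.5, 22.5; 5.00: 17.3, 11.4; 8.00: 21.7, 5.3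
- birch (time / h: monomer in chains / %, free monomer / %): 0.500: 2.6, 68.0; 1.50: 9.4, 36.7; 3.00: 21.3, 18.2; 5.00: 29.3, 6.7; 6.00: 30.0, 5.2; 8.00: 33.1, 3.4

(readings scatter by 0.5 percentage points)



1. the flask that ends with the higher amount of monomer in chains, in percent of the free monomer charged, or "neither" when 2 percentage points or less lies between them (noon / autumn / neither)
2. final monomer in chains, as a percentage of the free monomer charged, in noon
3. final monomer in chains, as a percentage of the free monomer charged, in autumn

- The elm readings seem to disagree: chains hold 22.9% of all free monomer lost by 8.00 h, yet 72.1% of that lost between 5.00 h and 8.00 h.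
- My own reckoning takes chain growth as first order in free monomer f and the side loss as second order. Their ratio, a selectivity factor, is then f×/f, where f× is the crossing: the free monomer level at which both consume it equally fast. Below f×, chains lead, which clears the elm puzzle.
- The stretch from 3.00 h to 5.00 h reads f× in elm as 18.5%. The stretch from 3.00 h to 5.00 h reads it in birch as 28.5%.
- Taking f× as proportional to initiator and averaging both readings per mM gives noon 24.0%, its crossing level of free monomer, and autumn 12.0%.
- Below the crossing, chains take the share f×/(f×+f) of each small loss, so summing from a level a down to a level b adds f× × ln((f×+a)/(f×+b)). From f× down to zero that is f× × ln(2), which takes free monomer as used up by the asked time.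
- Interpolated chains at the crossing read 13.6% in elm and 14.7% in birch. Their mean, 14.1%, is assumed for both new flasks.
- This gives noon 30.8% and autumn 22.5%, a gap of 8.3 percentage points, wider than the margin of 2 points.
- The forecast says noon, with 30% (27.5% to 32.5%) in noon and 19.5% (16.5% to 22%) in autumn, reasoning that “Chains therefore compete with the side loss”. Its autumn figure lies below my reckoning.
- The flasks give 30.8% in noon and 21.5% in autumn, so the answer is noon.

    free monomer + initiator → living end + monomer in chains (k = 0.0110 L mol⁻¹ min⁻¹)
    free monomer + living end → monomer in chains + living end, rate k2*[living end]*[free monomer] (k = 47.0 L mol⁻¹ min⁻¹)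
    2 living end ⇌ resting dimer, settled at all times (K = 410 L mol⁻¹)
    2 free monomer → self-condensation product (k = 0.0700 L mol⁻¹ min⁻¹)
    monomer in chains → over-reaction product (k = 5.20 × 10⁻⁶ min⁻¹)

- In noon, self-condensation ran early: by 6.00 h it had 99.1% of its turnover up to 12 h behind it, with free monomer at 6.86%. Noon's chain growth passed the midpoint of its turnover up to 12 h at 2.85 h. In autumn, the sum with the autumn f× carries the 15.7% in chains at 6.00 h to 20.8% by 12 h, against 21.5%. The noon flask at 3.00 h, with 20.4% free and 16.2% in chains, is carried by the noon f× to 30.0% by 12 h, against 30.8%.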